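The cyclopenta[c]pyridine is cut at C7–C7a, and the adjacent fully substituted carbinol carbons C5 and C6 of the five-membered ring are traced back to one alkene. For that purpose the ester carbon on C5 and C7 are tied into a flat butenolide that carries a (+)-menthyl acetal at C7, the methyl group on C6 and a 5-bromo-2-chloropyridin-4-yl ring (future C4a; Br at C7a, Cl at C3) on C5. One syn-dihydroxylation anti to the menthyloxy group makes both C–O bonds and both stereocentres; after lactone opening, rotation about C5–C6 turns the lactone-cis diol into the trans diol of the carbocycle, which is then closed at C7–C7a and armed with the dienyl chain at C3.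

Key step: step 5

Assumption: as for the unsubstituted menthyloxybutenolide, the less soluble acetal epimer of the (+)-menthyl series is taken to be the (S)-epimer 6 (if the other epimer crystallised, (−)-menthol would give the same (S)-acetal); locants C1–C7a are those of the cyclopenta[c]pyridine core of 24.

Step 1
Reactants: 1 glyoxylic acid (used as its monohydrate); 2 propanal
Product: 3 5-hydroxy-4-methylfuran-2(5H)-one (racemic lactol)
Conditions: morpholine hydrochloride, 1,4-dioxane/H2O, reflux
Reagents that add atoms: none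
Why: A Mannich-type aldol condensation (amine-salt-mediated) joins the α-carbon of propanal to the aldehyde carbon of glyoxylic acid, and dehydration followed by lactol closure of the cis-formyl acid gives the hydroxybutenolide, a well-established transformation in which the lactol carbon stays racemic.

Step 2
Reactants: 3 5-hydroxy-4-methylfuran-2(5H)-one; 4 (+)-menthol
Product: 6 (5S)-5-[(1S,2R,5S)-menthyloxy]-4-methylfuran-2(5H)-one, via acetal epimer mixture 5 (not isolated)
Conditions: CSA (cat.), toluene, reflux with azeotropic removal of water; crystallisation from hexane, −20 °C; mother liquor re-equilibrated with CSA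
Reagents that add atoms: none
Why: Acid-catalysed acetalisation of the lactol gives both epimers at the acetal carbon (future C7), which interconvert under the acidic conditions, so that selective crystallisation of the (S)-epimer together with re-equilibration of the mother liquor sets this stereocentre, as is established for the parent menthyloxybutenolide.

Step 3
Reactants: 6 (5S)-5-[(1S,2R,5S)-menthyloxy]-4-methylfuran-2(5H)-one
Product: 8 (5S)-3-bromo-5-[(1S,2R,5S)-menthyloxy]-4-methylfuran-2(5H)-one, via dibromolactone 7 (not isolated)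
Conditions: Br2, CH2Cl2, 0→25 °C; then Et3N, 0 °C
Reagents that add atoms: bromine BrBr
Why: Bromination–dehydrobromination: bromine adds across the conjugated alkene and triethylamine then removes the acidic α-proton with loss of the β-bromide (E1cB), which returns the butenolide with bromine on the α-carbon (future C5) without touching the acetal centre under these non-acidic conditions.

Step 4
Reactants: 8 (5S)-3-bromo-5-[(1S,2R,5S)-menthyloxy]-4-methylfuran-2(5H)-one; 9 5-bromo-2-chloro-4-iodopyridine
Product: 12 (5S)-3-(5-bromo-2-chloropyridin-4-yl)-5-[(1S,2R,5S)-menthyloxy]-4-methylfuran-2(5H)-one, via pyridylmagnesium chloride 10 (not isolated), via pyridylzinc chloride 11 (not isolated)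
Conditions: 9, iPrMgCl·LiCl, THF, −40 °C; ZnCl2, −40→25 °C; then 8, Pd2(dba)3 (cat.), P(2-furyl)3, THF, 50 °C
Reagents that add atoms: none
Why: Negishi coupling: iodine–magnesium exchange is selective for the C–I bond at −40 °C, transmetalation to zinc gives a stable arylzinc, and zerovalent palladium inserts into the activated α-bromo enoate C–Br bond in preference to the hindered pyridyl C–Br and the C–Cl bonds, so the C4a–C5 bond forms with both ring halogens retained.

Step 5
Reactants: 12 (5S)-3-(5-bromo-2-chloropyridin-4-yl)-5-[(1S,2R,5S)-menthyloxy]-4-methylfuran-2(5H)-one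
Product: 14 (3R,4S,5S)-3-(5-bromo-2-chloropyridin-4-yl)-3,4-dihydroxy-5-[(1S,2R,5S)-menthyloxy]-4-methyldihydrofuran-2(3H)-one, via osmate ester 13 (not isolated)
Conditions: OsO4 (10 mol %), NMO, citric acid, acetone/t-BuOH/H2O, 25→40 °C
Reagents that add atoms: osmium tetroxide O=[Os](=O)(=O)=O; N-methylmorpholine N-oxide C[N+]1([O-])CCOCC1; water O
Why: The alkene and OsO4 combine in a concerted (3+2) cycloaddition to the hexavalent osmium glycolate 13, which NMO reoxidises and water cleaves, so the two new hydroxyls necessarily sit on the same face and are cis on the lactone ring. The closest known reaction type is the osmium-catalysed syn-dihydroxylation of α,β-unsaturated lactones with an amine N-oxide as terminal oxidant, taken here to a tetrasubstituted case, with citric acid added to speed hydrolysis of the hindered osmate and to keep the medium non-basic. No ring is closed, so no mode of closure has to be met. Both new stereocentres, C5 (R) and C6 (S), are controlled by the C7 acetal: the menthyloxy group blocks its own face of the flat five-membered ring and the oxidant adds from the face of the acetal hydrogen. The step needs face selectivity and chemoselectivity; the first is secured by the resident stereocentre directly next to C6, the second by the absence of any other alkene and by the halogenated pyridine nitrogen, which is too weakly basic to ligate osmium. Once the lactone is opened, rotation about C5–C6 turns this cis-diol into the trans-diol of the carbocycle with the C5 hydroxyl cis to the C6 methyl, as the target demands.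

Step 6
Reactants: 14 (3R,4S,5S)-3-(5-bromo-2-chloropyridin-4-yl)-3,4-dihydroxy-5-[(1S,2R,5S)-menthyloxy]-4-methyldihydrofuran-2(3H)-one
Product: 15 (3R,4S)-3-(5-bromo-2-chloropyridin-4-yl)-3,4,5-trihydroxy-4-methyldihydrofuran-2(3H)-one (lactol, both C5 anomers)
Conditions: aq HCl (2 M), 1,4-dioxane, 70 °C
Reagents that add atoms: water O
Why: Acid-catalysed hydrolysis of the acyloxy acetal (a pseudo-ester) releases the auxiliary for recovery and leaves the lactol form of the 4-oxo acid; C5 and C6 are fully substituted carbinol carbons that cannot epimerise, and the new lactol centre is of no consequence.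

Step 7
Reactants: 15 (3R,4S)-3-(5-bromo-2-chloropyridin-4-yl)-3,4,5-trihydroxy-4-methyldihydrofuran-2(3H)-one
Product: 16 methyl (2R,3S)-2-(5-bromo-2-chloropyridin-4-yl)-2,3-dihydroxy-3-methyl-4-oxobutanoate
Conditions: KHCO3, MeI, DMF, 0→25 °C
Reagents that add atoms: iodomethane CI
Why: Mild base opens the pseudo-acid to its carboxylate, and SN2 O-alkylation of that carboxylate with iodomethane traps the open-chain form as the normal methyl ester with the C7 aldehyde free, hydrogencarbonate being too weak a base to start a retro-aldol cleavage.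

Step 8
Reactants: 16 methyl (2R,3S)-2-(5-bromo-2-chloropyridin-4-yl)-2,3-dihydroxy-3-methyl-4-oxobutanoate
Product: 17 methyl (5R,6R)-3-chloro-5,6,7-trihydroxy-6-methyl-6,7-dihydro-5H-cyclopenta[c]pyridine-5-carboxylate (both C7 epimers)
Conditions: CrCl2 (excess), NiCl2 (cat.), degassed DMF, 25→50 °C
Reagents that add atoms: none
Why: Nozaki–Hiyama–Kishi reaction: zerovalent nickel inserts into the C7a–Br bond, transmetalation to trivalent chromium gives an aryl nucleophile that adds 5-exo-trig to the C7 aldehyde while tolerating the free tertiary hydroxyls, the ester and the C3 chloride, and the new C7 carbinol centre, formed without control, is erased by the oxidation in step 12.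

Step 9
Reactants: 18 (S)-2-methylbutan-1-ol
Product: 20 (2E,4S)-2,4-dimethylhex-2-enal, via (S)-2-methylbutanal 19 (not isolated)
Conditions: TEMPO (cat.), KBr (cat.), NaOCl, NaHCO3, CH2Cl2/H2O, 0 °C; dried solution, then Ph3P=C(CH3)CHO, toluene, 80 °C
Reagents that add atoms: 2-(triphenylphosphoranylidene)propanal CC(C=O)=P(c1ccccc1)(c1ccccc1)c1ccccc1
Why: TEMPO/hypochlorite oxidation gives the α-branched aldehyde without racemisation, and Wittig olefination with the formyl-stabilised ylide under base-free conditions gives the (E)-trisubstituted enal, the stereocentre of the chain being carried over unchanged from the alcohol.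

Step 10
Reactants: 20 (2E,4S)-2,4-dimethylhex-2-enal
Product: 21 2-[(1E,3E,5S)-3,5-dimethylhepta-1,3-dien-1-yl]-4,4,5,5-tetramethyl-1,3,2-dioxaborolane
Conditions: CrCl2, LiI, Cl2CHB(pin), THF, 25 °C
Reagents that add atoms: 2-(dichloromethyl)-4,4,5,5-tetramethyl-1,3,2-dioxaborolane ClC(Cl)B1OC(C)(C)C(C)(C)O1
Why: Takai–Utimoto-type boron olefination: the geminal dichromium species generated from the dihalomethylboronate adds to the aldehyde and eliminates to the (E)-alkenylboronate, which here extends the enal to the (1E,3E)-dienylboronate without touching the remote stereocentre.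

Step 11
Reactants: 17 methyl (5R,6R)-3-chloro-5,6,7-trihydroxy-6-methyl-6,7-dihydro-5H-cyclopenta[c]pyridine-5-carboxylate; 21 2-[(1E,3E,5S)-3,5-dimethylhepta-1,3-dien-1-yl]-4,4,5,5-tetramethyl-1,3,2-dioxaborolane
Product: 22 methyl (5R,6R)-3-[(1E,3E,5S)-3,5-dimethylhepta-1,3-dien-1-yl]-5,6,7-trihydroxy-6-methyl-6,7-dihydro-5H-cyclopenta[c]pyridine-5-carboxylate (both C7 epimers)
Conditions: Pd(OAc)2 (cat.), SPhos, K3PO4, THF/H2O, 40 °C
Reagents that add atoms: none
Why: Suzuki–Miyaura coupling at the only remaining carbon–halogen bond, the C3–Cl bond of the 2-chloropyridine, proceeds with retention of the diene geometry, and it is placed before the C7 ketone exists so that the basic medium meets only the triol, which offers no β-hydroxy ketone for retro-aldol ring opening.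

Step 12
Reactants: 22 methyl (5R,6R)-3-[(1E,3E,5S)-3,5-dimethylhepta-1,3-dien-1-yl]-5,6,7-trihydroxy-6-methyl-6,7-dihydro-5H-cyclopenta[c]pyridine-5-carboxylate
Product: 23 methyl (5R,6S)-3-[(1E,3E,5S)-3,5-dimethylhepta-1,3-dien-1-yl]-5,6-dihydroxy-6-methyl-7-oxo-6,7-dihydro-5H-cyclopenta[c]pyridine-5-carboxylate
Conditions: IBX, DMSO, 25 °C
Reagents that add atoms: none
Why: IBX oxidation converts the single secondary (pyridylic) alcohol into the ketone, leaves the tertiary hydroxyls untouched and does not cleave 1,2-diols, and both C7 epimers converge on one ketone.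

Step 13
Reactants: 23 methyl (5R,6S)-3-[(1E,3E,5S)-3,5-dimethylhepta-1,3-dien-1-yl]-5,6-dihydroxy-6-methyl-7-oxo-6,7-dihydro-5H-cyclopenta[c]pyridine-5-carboxylate
Product: 24 methyl (5R,6S)-6-acetoxy-3-[(1E,3E,5S)-3,5-dimethylhepta-1,3-dien-1-yl]-5-hydroxy-6-methyl-7-oxo-6,7-dihydro-5H-cyclopenta[c]pyridine-5-carboxylate (CNP0483502.1)
Conditions: Ac2O, DMAP (cat.), pyridine, 0→25 °C
Reagents that add atoms: acetic anhydride CC(=O)OC(C)=O
Why: DMAP-catalysed acylation is expected at the C6 hydroxyl of the α-ketol, which is the less hindered and more nucleophilic of the two tertiary alcohols (the C5 hydroxyl is flanked by the ester, the ring-fusion carbon and quaternary C6 and is deactivated by ester and pyridine), and the trans arrangement of the two oxygens on the five-membered ring rules out later acyl migration.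

Compound list

In the lactones, ring positions 3, 4 and 5 are the future C5, C6 and C7. The C6 descriptor reads R in triols 17 and 22 only because the CIP rank of C7 changes; the geometry is the same throughout.

1 | glyoxylic acid | O=CC(=O)O | starting material
2 | propanal | CCC=O | starting material
3 | 5-hydroxy-4-methylfuran-2(5H)-one (racemic) | OC1OC(=O)C=C1C | intermediate
4 | (+)-menthol, (1S,2R,5S)-2-isopropyl-5-methylcyclohexan-1-ol | CC(C)[C@H]1CC[C@H](C)C[C@@H]1O | starting material
5 | 5-[(1S,2R,5S)-menthyloxy]-4-methylfuran-2(5H)-one, both acetal epimers | O1C(O[C@H]2C[C@@H](C)CC[C@@H]2C(C)C)C(C)=CC1=O | intermediate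
6 | (5S)-5-[(1S,2R,5S)-menthyloxy]-4-methylfuran-2(5H)-one | O1[C@H](O[C@H]2C[C@@H](C)CC[C@@H]2C(C)C)C(C)=CC1=O | intermediate
7 | (5S)-3,4-dibromo-5-[(1S,2R,5S)-menthyloxy]-4-methyldihydrofuran-2(3H)-one (C3/C4 not defined) | O1[C@H](O[C@H]2C[C@@H](C)CC[C@@H]2C(C)C)C(C)(Br)C(Br)C1=O | intermediate
8 | (5S)-3-bromo-5-[(1S,2R,5S)-menthyloxy]-4-methylfuran-2(5H)-one | O1[C@H](O[C@H]2C[C@@H](C)CC[C@@H]2C(C)C)C(C)=C(Br)C1=O | intermediate
9 | 5-bromo-2-chloro-4-iodopyridine | Clc1cc(I)c(Br)cn1 | starting material
10 | (5-bromo-2-chloropyridin-4-yl)magnesium chloride (LiCl complex) | Cl[Mg]c1cc(Cl)ncc1Br | intermediate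
11 | (5-bromo-2-chloropyridin-4-yl)zinc chloride | Cl[Zn]c1cc(Cl)ncc1Br | intermediate
12 | (5S)-3-(5-bromo-2-chloropyridin-4-yl)-5-[(1S,2R,5S)-menthyloxy]-4-methylfuran-2(5H)-one | O1[C@H](O[C@H]2C[C@@H](C)CC[C@@H]2C(C)C)C(C)=C(c2cc(Cl)ncc2Br)C1=O | intermediate
13 | cyclic dioxo-osmium 3,4-glycolate of 12, on the face anti to the menthyloxy group | O1[C@H](O[C@H]2C[C@@H](C)CC[C@@H]2C(C)C)[C@@]3(C)O[Os](=O)(=O)O[C@@]3(c2cc(Cl)ncc2Br)C1=O | intermediate
14 | (3R,4S,5S)-3-(5-bromo-2-chloropyridin-4-yl)-3,4-dihydroxy-5-[(1S,2R,5S)-menthyloxy]-4-methyldihydrofuran-2(3H)-one | O1[C@H](O[C@H]2C[C@@H](C)CC[C@@H]2C(C)C)[C@@](C)(O)[C@@](c2cc(Cl)ncc2Br)(O)C1=O | intermediate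
15 | (3R,4S)-3-(5-bromo-2-chloropyridin-4-yl)-3,4,5-trihydroxy-4-methyldihydrofuran-2(3H)-one (both C5 anomers) | O1C(O)[C@@](C)(O)[C@@](c2cc(Cl)ncc2Br)(O)C1=O | intermediate
16 | methyl (2R,3S)-2-(5-bromo-2-chloropyridin-4-yl)-2,3-dihydroxy-3-methyl-4-oxobutanoate | O=C[C@@](C)(O)[C@@](c1cc(Cl)ncc1Br)(O)C(=O)OC | intermediate
17 | methyl (5R,6R)-3-chloro-5,6,7-trihydroxy-6-methyl-6,7-dihydro-5H-cyclopenta[c]pyridine-5-carboxylate (both C7 epimers) | Clc1cc2c(cn1)C(O)[C@@](C)(O)[C@@]2(O)C(=O)OC | intermediate
18 | (S)-2-methylbutan-1-ol | CC[C@H](C)CO | starting material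
19 | (S)-2-methylbutanal | CC[C@H](C)C=O | intermediate
20 | (2E,4S)-2,4-dimethylhex-2-enal | CC[C@H](C)/C=C(C)/C=O | intermediate
21 | 2-[(1E,3E,5S)-3,5-dimethylhepta-1,3-dien-1-yl]-4,4,5,5-tetramethyl-1,3,2-dioxaborolane | CC[C@H](C)/C=C(C)/C=C/B1OC(C)(C)C(C)(C)O1 | intermediate
22 | methyl (5R,6R)-3-[(1E,3E,5S)-3,5-dimethylhepta-1,3-dien-1-yl]-5,6,7-trihydroxy-6-methyl-6,7-dihydro-5H-cyclopenta[c]pyridine-5-carboxylate (both C7 epimers) | CC[C@H](C)/C=C(C)/C=C/c1cc2c(cn1)C(O)[C@@](C)(O)[C@@]2(O)C(=O)OC | intermediate
23 | methyl (5R,6S)-3-[(1E,3E,5S)-3,5-dimethylhepta-1,3-dien-1-yl]-5,6-dihydroxy-6-methyl-7-oxo-6,7-dihydro-5H-cyclopenta[c]pyridine-5-carboxylate | CC[C@H](C)/C=C(C)/C=C/c1cc2c(cn1)C(=O)[C@@](C)(O)[C@@]2(O)C(=O)OC | intermediate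
24 | methyl (5R,6S)-6-acetoxy-3-[(1E,3E,5S)-3,5-dimethylhepta-1,3-dien-1-yl]-5-hydroxy-6-methyl-7-oxo-6,7-dihydro-5H-cyclopenta[c]pyridine-5-carboxylate | CC[C@H](C)/C=C(C)/C=C/c1cc2c(cn1)C(=O)[C@@](C)(OC(C)=O)[C@@]2(O)C(=O)OC | target

Total step count: 13. Longest linear sequence: 11 steps (steps 1–8 and 11–13, from glyoxylic acid and propanal); the side chain (steps 9 and 10) joins at step 11.

Steps most likely to fail

Step 5. The (3+2) addition to the tetrasubstituted, electron-poor and ortho-hindered alkene may stall, or turnover may stop at the hindered osmate ester; forcing the reaction by heat could erode the face selectivity. The fallback sets out from 12 and comes back at 14. Osmium is replaced by ruthenium tetroxide generated in the flask (RuCl3 cat., NaIO4, CeCl3 cat., EtOAc/MeCN/H2O, 0 °C, short contact time). This is a far more reactive oxidant for hindered and electron-poor alkenes, it runs through a different metal-oxo cycle with periodate as terminal oxidant, and it should again add anti to the acetal substituent. It gives 14 directly, so no compound outside the list arises (F0).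

Step 8. Insertion of zerovalent nickel into the hindered C7a–Br bond may be slow, so that reduction or pinacol coupling of the α-hydroxy aldehyde, or insertion at C3–Cl, takes over. The fallback sets out from 12 and comes back at 17. The bromide is exchanged for iodide before the key step by a copper-catalysed aromatic Finkelstein reaction (CuI cat., NaI, trans-N,N'-dimethylcyclohexane-1,2-diamine, 1,4-dioxane, 110 °C; the chloride does not exchange). This gives (5S)-3-(2-chloro-5-iodopyridin-4-yl)-5-[(1S,2R,5S)-menthyloxy]-4-methylfuran-2(5H)-one F1. The conditions of steps 5, 6 and 7 then lead through the osmate ester F2 to the iodo diol lactone F3, the iodo lactol F4 and methyl (2R,3S)-2-(2-chloro-5-iodopyridin-4-yl)-2,3-dihydroxy-3-methyl-4-oxobutanoate F5. Its aryl iodide is the classical partner of the Nozaki–Hiyama–Kishi reaction (CrCl2, NiCl2 cat., DMF, 25 °C) and should close to 17 well ahead of any reaction at C3–Cl.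

Step 4. Zerovalent palladium may insert into the C–Br bond of the arylzinc or of the product (oligomerisation), or transmetalation of the hindered, electron-poor arylzinc may be slow, with reduction or homocoupling of 8. The fallback sets out from 8 and comes back at 12, and it reverses the polarity of the coupling. Stannylation of 8 with hexamethylditin (Me3SnSnMe3, Pd(PPh3)4, toluene, 90 °C) gives (5S)-5-[(1S,2R,5S)-menthyloxy]-4-methyl-3-(trimethylstannyl)furan-2(5H)-one F6. Stille coupling of this stannane with 9 (Pd(PPh3)4, CuI, CsF, DMF, 45 °C) then takes place at the C–I bond, far ahead of C–Br and C–Cl, and gives 12.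

Further compounds
F0 | step 5 | none | none
F1 | step 8 | (5S)-3-(2-chloro-5-iodopyridin-4-yl)-5-[(1S,2R,5S)-menthyloxy]-4-methylfuran-2(5H)-one | O1[C@H](O[C@H]2C[C@@H](C)CC[C@@H]2C(C)C)C(C)=C(c2cc(Cl)ncc2I)C1=O
F2 | step 8 | cyclic dioxo-osmium 3,4-glycolate of F1, anti to the menthyloxy group | O1[C@H](O[C@H]2C[C@@H](C)CC[C@@H]2C(C)C)[C@@]3(C)O[Os](=O)(=O)O[C@@]3(c2cc(Cl)ncc2I)C1=O
F3 | step 8 | (3R,4S,5S)-3-(2-chloro-5-iodopyridin-4-yl)-3,4-dihydroxy-5-[(1S,2R,5S)-menthyloxy]-4-methyldihydrofuran-2(3H)-one | O1[C@H](O[C@H]2C[C@@H](C)CC[C@@H]2C(C)C)[C@@](C)(O)[C@@](c2cc(Cl)ncc2I)(O)C1=O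
F4 | step 8 | (3R,4S)-3-(2-chloro-5-iodopyridin-4-yl)-3,4,5-trihydroxy-4-methyldihydrofuran-2(3H)-one (both C5 anomers) | O1C(O)[C@@](C)(O)[C@@](c2cc(Cl)ncc2I)(O)C1=O
F5 | step 8 | methyl (2R,3S)-2-(2-chloro-5-iodopyridin-4-yl)-2,3-dihydroxy-3-methyl-4-oxobutanoate | O=C[C@@](C)(O)[C@@](c1cc(Cl)ncc1I)(O)C(=O)OC
F6 | step 4 | (5S)-5-[(1S,2R,5S)-menthyloxy]-4-methyl-3-(trimethylstannyl)furan-2(5H)-one | O1[C@H](O[C@H]2C[C@@H](C)CC[C@@H]2C(C)C)C(C)=C([Sn](C)(C)C)C1=O
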